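The reagent is what grey, red, ochre and blue differ in, so I turn the question round and ask what would have to be true of the given numbers for the share of target to move along that row.

all flasks: substrate 0.24 M; capture agent 4.80 mM; time 12 h

|  | reagent |
|---|---|
| grey | 0.500 M |
| red | 0.800 M |
| ochre | 1.00 M |
| blue | 1.50 M |

    substrate + reagent ⇌ open intermediate (K1 = 5.0 /M, k1 = 0.00140 /M/s)
    open intermediate → target (k2 = 4.00 × 10⁻⁴ /s)
    open intermediate → side product (k3 = 1.43 × 10⁻⁴ /s)
    open intermediate + capture agent → trapped intermediate (k4 = 3.47 × 10⁻⁴ /M/s)

1. share of target in all that became target or side product or trapped intermediate for grey, red, ochre, blue, in this order
2. how that number moves from the first to the last of them (falls all the way / falls, then rises / hardly changes / rises all the way / rises, then falls)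

- "hardly changes" means that all values lie within two and a half points (for a concentration: within two and a half percent of the largest)
- run time (grey): 12 h

The reagent enters at the first step, which makes the open intermediate. Once formed, the open intermediate either falls back, which adds nothing to the count, or goes on by 3 exits, and the reagent stands in none of those. Each exit's rate carries the same concentration of open intermediate, so that concentration cancels from their ratio. I therefore define the exit share, the usual selectivity, as k2 divided by the sum of k2, k3 and k4 times the capture agent as charged, and it comes to 73.4%.

The capture agent can only fall during a run, so I solve the two ends. With the capture agent as charged, the exit share is the value above. With the capture agent gone, it rises to 73.7%, which is higher. The share in any of these flasks must lie between those ends, whatever the reagent does. The opposite outcome therefore needs a gap between the ends wider than the margin stated above. That gap depends on capture against the other two exits, and capture runs at 1.67 × 10⁻⁶ /s against 5.43 × 10⁻⁴ /s, much the slower. These flasks, with one charge of capture agent, stand at a gap of 0.30 percentage points, inside that margin, so I commit to a flat row between the two ends.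

The forecast, with the words “All four runs therefore end the same”, gives 73.45%, 73.45%, 73.45% and 73.45%, and says the share hardly changes.

The simulation gives 73.5%, 73.5%, 73.5% and 73.5%, so the share hardly changes. At the end grey keeps 52% of its reagent and blue keeps 84%. Put to use on blue, where 0% of the substrate charged is left after 12.0 h, the two ends of the exit share place the target between 0.176 M and 0.177 M, and blue holds 73.5% of the substrate charged as target.

Its constants are those of an exercise.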